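**Plan**

- The retrosynthesis first cuts O1–C2 of the pyran ring (ring C). This is possible because the 4′-OH of ring B is para to C1′, so C2 can be flattened into a para-quinone methide and recaptured by the oxygen on C8a of ring A. The precursor is a racemic 1,3-diarylpropan-1-ol.
- The carbinol is traced to a dihydrochalcone, which is cut at C3–C4 (aldol condensation) into a ring-B acetophenone and a ring-A benzaldehyde.
- The aryl–carbon bonds are cut last: C6–C(quaternary) of the 1,1-dimethylallyl group (γ-selective allyl–aryl coupling) and the C2′– and C5′–prenyl bonds (two O→C Claisen rearrangements). The Claisen steps are run one at a time, because a catechol bis(1,1-dimethylallyl) ether with a para-acyl group can divert into an ipso-Claisen/Diels–Alder cage.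
- Forward: ring-B ketone (steps 1–7), ring-A aldehyde (steps 8–9), aldol union and adjustment of oxidation level (steps 10–13). Rings A and B are bought; ring C is the only ring made and closes last.
- Stereochemistry: the single stereocentre C2 is set in the last step by a chiral phosphoric acid. The carbinol configuration is erased on ionisation, so both enantiomers of the precursor converge on (2S).

Key step: step 14

Assumption: the sense of induction of the phosphoric acid cannot be predicted with confidence for this substrate; the (R)-catalyst is written, and its antipode is to be used if a pilot run shows that it leads to the (2R)-flavan.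

**Route**

Step 1
Reactants: 1 2-methylbut-3-en-2-ol
Product: 2 tert-butyl (2-methylbut-3-en-2-yl) carbonate
Conditions: n-BuLi, THF, −78 → 0 °C; Boc2O, 0 °C → rt
Reagents that add atoms: di-tert-butyl dicarbonate, CC(C)(C)OC(=O)OC(=O)OC(C)(C)C
Why: O-acylation of the lithium alkoxide of the tertiary allylic alcohol should give the mixed carbonate, the usual leaving-group form for palladium π-allyl chemistry.

Step 2
Reactants: 3 3′,4′-dihydroxyacetophenone; 2 tert-butyl (2-methylbut-3-en-2-yl) carbonate
Product: 4 1-[3-hydroxy-4-(2-methylbut-3-en-2-yloxy)phenyl]ethan-1-one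
Conditions: 2 (1.05 equiv), Pd(PPh3)4 (cat.), THF, 0 °C
Reagents that add atoms: none
Why: Tsuji–Trost O-allylation, in which the tert-butoxide released from the carbonate ionises the more acidic 4-OH (para to the acetyl group) and the phenoxide attacks the π-(1,1-dimethylallyl)palladium complex at its substituted terminus under kinetic control at low temperature, which should give the tertiary monoether.

Step 3
Reactants: 4 1-[3-hydroxy-4-(2-methylbut-3-en-2-yloxy)phenyl]ethan-1-one
Product: 6 1-[3,4-dihydroxy-5-(3-methylbut-2-en-1-yl)phenyl]ethan-1-one, via Claisen dienone 5 (not isolated)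
Conditions: PhMe, 120 °C (sealed tube), Ar
Reagents that add atoms: none
Why: Aromatic Claisen rearrangement, which delivers the allyl unit with allylic inversion to C5, the only unsubstituted ortho position, so the 1,1-dimethylallyl ether becomes a C-prenyl group and dienone 5 re-aromatises by enolisation, while migration to C3 (bearing OH) is reversible and unproductive.

Step 4
Reactants: 6 1-[3,4-dihydroxy-5-(3-methylbut-2-en-1-yl)phenyl]ethan-1-one
Product: 7 1-[3-hydroxy-4-(methoxymethoxy)-5-(3-methylbut-2-en-1-yl)phenyl]ethan-1-one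
Conditions: MOMCl (1.05 equiv), K2CO3 (1.1 equiv), acetone, 0 °C → rt
Reagents that add atoms: chloromethyl methyl ether, COCCl
Why: O-alkylation (Williamson type) with one equivalent of weak base should ionise only the 4-OH para to the acyl group, as in the known 4-O-selective alkylations of 3,4-dihydroxyaryl carbonyl compounds, leaving the 3-OH free for the second etherification.

Step 5
Reactants: 7 1-[3-hydroxy-4-(methoxymethoxy)-5-(3-methylbut-2-en-1-yl)phenyl]ethan-1-one; 2 tert-butyl (2-methylbut-3-en-2-yl) carbonate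
Product: 8 1-[4-(methoxymethoxy)-3-(2-methylbut-3-en-2-yloxy)-5-(3-methylbut-2-en-1-yl)phenyl]ethan-1-one
Conditions: 2 (1.2 equiv), Pd(PPh3)4 (cat.), THF, 0 °C
Reagents that add atoms: none
Why: Tsuji–Trost O-allylation of the only free phenol, again at the tertiary terminus of the π-allyl complex under kinetic control; the C-prenyl group and the MOM ether are inert to Pd(0).

Step 6
Reactants: 8 1-[4-(methoxymethoxy)-3-(2-methylbut-3-en-2-yloxy)-5-(3-methylbut-2-en-1-yl)phenyl]ethan-1-one
Product: 10 1-[3-hydroxy-4-(methoxymethoxy)-2,5-bis(3-methylbut-2-en-1-yl)phenyl]ethan-1-one, via Claisen dienone 9 (not isolated)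
Conditions: PhMe, 120 °C (sealed tube), Ar
Reagents that add atoms: none
Why: Aromatic Claisen rearrangement to C2, the only open ortho position (migration toward a meta-acyl group is also the electronically preferred direction); the neighbouring oxygen carries a MOM group and no allyl ether, so an ipso shift to C4 can only revert and no Diels–Alder diversion is available.

Step 7
Reactants: 10 1-[3-hydroxy-4-(methoxymethoxy)-2,5-bis(3-methylbut-2-en-1-yl)phenyl]ethan-1-one
Product: 11 1-[3,4-bis(methoxymethoxy)-2,5-bis(3-methylbut-2-en-1-yl)phenyl]ethan-1-one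
Conditions: MOMCl, iPr2NEt, CH2Cl2, 0 → 40 °C
Reagents that add atoms: chloromethyl methyl ether, COCCl
Why: Standard MOM protection of the remaining phenol with an amine base (which avoids enolising the methyl ketone) should give a ketone with no acidic OH for the aldol and hydride steps.

Step 8
Reactants: 12 5-bromo-2,4-dihydroxybenzaldehyde
Product: 13 5-bromo-2,4-bis(methoxymethoxy)benzaldehyde
Conditions: NaH, MOMCl, DMF, 0 °C → rt
Reagents that add atoms: chloromethyl methyl ether, COCCl
Why: Double O-alkylation of the phenoxides (the hydrogen-bonded 2-OH needs the strong base) on a non-enolisable aldehyde; a routine protection.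

Step 9
Reactants: 13 5-bromo-2,4-bis(methoxymethoxy)benzaldehyde; 14 4,4,5,5-tetramethyl-2-(3-methylbut-2-en-1-yl)-1,3,2-dioxaborolane (prenylboronic acid pinacol ester)
Product: 15 2,4-bis(methoxymethoxy)-5-(2-methylbut-3-en-2-yl)benzaldehyde
Conditions: 14 (1.5 equiv), Pd(OAc)2/dialkylbiarylphosphine (γ-selective ligand, fixed by a short screen), aq K3PO4, MeCN, 70 °C
Reagents that add atoms: none
Why: Ligand-controlled γ-selective Suzuki–Miyaura allyl–aryl coupling, in which SE2′ transmetalation of the prenylboronate gives the tertiary σ-allylpalladium aryl species and a ligand that makes reductive elimination faster than σ–π–σ isomerisation should give the quaternary benzylic carbon, a known outcome for 3,3-disubstituted allylboronates with aryl bromides; aldehyde and MOM ethers tolerate aqueous phosphate.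

Step 10
Reactants: 11 1-[3,4-bis(methoxymethoxy)-2,5-bis(3-methylbut-2-en-1-yl)phenyl]ethan-1-one; 15 2,4-bis(methoxymethoxy)-5-(2-methylbut-3-en-2-yl)benzaldehyde
Product: 17 (E)-1-[3,4-bis(methoxymethoxy)-2,5-bis(3-methylbut-2-en-1-yl)phenyl]-3-[2,4-bis(methoxymethoxy)-5-(2-methylbut-3-en-2-yl)phenyl]prop-2-en-1-one, via aldol adduct 16 (not isolated)
Conditions: KOH, EtOH–H2O, rt
Reagents that add atoms: none
Why: Claisen–Schmidt condensation, in which the methyl ketone enolate adds to the non-enolisable aldehyde and aldol 16 loses water (E1cB) to the conjugated (E)-enone, destroying the transient aldol stereocentre; all phenols are masked as base-stable MOM ethers.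

Step 11
Reactants: 17 (E)-1-[3,4-bis(methoxymethoxy)-2,5-bis(3-methylbut-2-en-1-yl)phenyl]-3-[2,4-bis(methoxymethoxy)-5-(2-methylbut-3-en-2-yl)phenyl]prop-2-en-1-one
Product: 18 1-[3,4-bis(methoxymethoxy)-2,5-bis(3-methylbut-2-en-1-yl)phenyl]-3-[2,4-bis(methoxymethoxy)-5-(2-methylbut-3-en-2-yl)phenyl]propan-1-one
Conditions: [(Ph3P)CuH]6, H2O, PhMe, rt
Reagents that add atoms: none
Why: Copper hydride conjugate reduction, which delivers hydride only to the β-carbon of the enone (the copper enolate is protonated by water) and should leave the isolated trisubstituted and monosubstituted alkenes, the MOM ethers and the saturated ketone untouched.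

Step 12
Reactants: 18 1-[3,4-bis(methoxymethoxy)-2,5-bis(3-methylbut-2-en-1-yl)phenyl]-3-[2,4-bis(methoxymethoxy)-5-(2-methylbut-3-en-2-yl)phenyl]propan-1-one
Product: 19 1-[3,4-dihydroxy-2,5-bis(3-methylbut-2-en-1-yl)phenyl]-3-[2,4-dihydroxy-5-(2-methylbut-3-en-2-yl)phenyl]propan-1-one
Conditions: 3 M HCl, MeOH, 40 °C, Ar
Reagents that add atoms: none
Why: Acid-catalysed acetal solvolysis of the four aryl MOM ethers, placed at the ketone oxidation level so that no ionisable benzylic alcohol is present while acid is in the flask; mild temperature and short contact are meant to spare the ortho-prenyl and 1,1-dimethylallyl phenols.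

Step 13
Reactants: 19 1-[3,4-dihydroxy-2,5-bis(3-methylbut-2-en-1-yl)phenyl]-3-[2,4-dihydroxy-5-(2-methylbut-3-en-2-yl)phenyl]propan-1-one
Product: 20 rac-1-[3,4-dihydroxy-2,5-bis(3-methylbut-2-en-1-yl)phenyl]-3-[2,4-dihydroxy-5-(2-methylbut-3-en-2-yl)phenyl]propan-1-ol
Conditions: NaBH4 (excess), MeOH–THF, 0 °C → rt, Ar; pH 7 phosphate buffer work-up, no acidic silica
Reagents that add atoms: none
Why: Borohydride reduction of the aryl ketone (slowed by the 4′-phenoxide, hence excess reagent) should give the benzylic alcohol; C2 is formed as a racemate on purpose because step 14 erases its configuration, and the labile 4-hydroxybenzylic alcohol is kept neutral and carried forward directly.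

Step 14
Reactants: 20 rac-1-[3,4-dihydroxy-2,5-bis(3-methylbut-2-en-1-yl)phenyl]-3-[2,4-dihydroxy-5-(2-methylbut-3-en-2-yl)phenyl]propan-1-ol
Product: 22 (2S)-2-[3,4-dihydroxy-2,5-bis(3-methylbut-2-en-1-yl)phenyl]-6-(2-methylbut-3-en-2-yl)-3,4-dihydro-2H-chromen-7-ol, via para-quinone methide 21 (not isolated)
Conditions: (R)-TRIP (10 mol %), 4 Å MS, CH2Cl2 (0.02 M), −20 °C; Et3N quench at full conversion
Reagents that add atoms: none
Why: The phosphoric acid protonates the benzylic hydroxyl of either enantiomer of 20 and water leaves with push from the para 4′-OH, so both enantiomers give the same planar para-quinone methide 21 (C2 exocyclic to ring B, carbonyl at C4′) held in a hydrogen-bonded complex with the phosphate; the C8a–OH, bound to the phosphoryl oxygen, then adds 1,6 to C2 and ring B re-aromatises. The closest known reaction type is the chiral-phosphoric-acid-catalysed enantioselective 1,6-addition of oxygen nucleophiles to para-quinone methides generated in situ from 4-hydroxybenzylic alcohols. The pyran ring closes in a 6-exo-trig mode, O1 attacking the exocyclic C2=C1′ bond. The C2 configuration is controlled by the catalyst alone, which shields one face of the quinone methide while delivering the phenol to the other, the carbinol configuration having been erased (stereoconvergence). The step needs O- over C-alkylation and must spare three acid-sensitive alkenes: only the C8a oxygen can reach C2 through a six-membered transition state, and the electron-rich 4′-hydroxyaryl ring allows ionisation with a weak acid at −20 °C, below the threshold for alkene protonation. The product ether must re-ionise more slowly than the carbinol, so the reaction should be quenched as soon as 20 is consumed.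

**Compound list**

1 | 2-methylbut-3-en-2-ol | C=CC(C)(C)O | starting material
2 | tert-butyl (2-methylbut-3-en-2-yl) carbonate | C=CC(C)(C)OC(=O)OC(C)(C)C | intermediate
3 | 3′,4′-dihydroxyacetophenone | CC(=O)c1ccc(O)c(O)c1 | starting material
4 | 1-[3-hydroxy-4-(2-methylbut-3-en-2-yloxy)phenyl]ethan-1-one | CC(=O)c1ccc(OC(C)(C)C=C)c(O)c1 | intermediate
5 | 4-acetyl-2-hydroxy-6-(3-methylbut-2-en-1-yl)cyclohexa-2,4-dien-1-one (racemic, not isolated) | CC(=O)C1=CC(CC=C(C)C)C(=O)C(O)=C1 | intermediate
6 | 1-[3,4-dihydroxy-5-(3-methylbut-2-en-1-yl)phenyl]ethan-1-one | CC(=O)c1cc(O)c(O)c(CC=C(C)C)c1 | intermediate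
7 | 1-[3-hydroxy-4-(methoxymethoxy)-5-(3-methylbut-2-en-1-yl)phenyl]ethan-1-one | CC(=O)c1cc(O)c(OCOC)c(CC=C(C)C)c1 | intermediate
8 | 1-[4-(methoxymethoxy)-3-(2-methylbut-3-en-2-yloxy)-5-(3-methylbut-2-en-1-yl)phenyl]ethan-1-one | CC(=O)c1cc(OC(C)(C)C=C)c(OCOC)c(CC=C(C)C)c1 | intermediate
9 | 5-acetyl-2-(methoxymethoxy)-3,6-bis(3-methylbut-2-en-1-yl)cyclohexa-2,4-dien-1-one (racemic, not isolated) | CC(=O)C1=CC(CC=C(C)C)=C(OCOC)C(=O)C1CC=C(C)C | intermediate
10 | 1-[3-hydroxy-4-(methoxymethoxy)-2,5-bis(3-methylbut-2-en-1-yl)phenyl]ethan-1-one | CC(=O)c1cc(CC=C(C)C)c(OCOC)c(O)c1CC=C(C)C | intermediate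
11 | 1-[3,4-bis(methoxymethoxy)-2,5-bis(3-methylbut-2-en-1-yl)phenyl]ethan-1-one | CC(=O)c1cc(CC=C(C)C)c(OCOC)c(OCOC)c1CC=C(C)C | intermediate
12 | 5-bromo-2,4-dihydroxybenzaldehyde | O=Cc1cc(Br)c(O)cc1O | starting material
13 | 5-bromo-2,4-bis(methoxymethoxy)benzaldehyde | O=Cc1cc(Br)c(OCOC)cc1OCOC | intermediate
14 | 4,4,5,5-tetramethyl-2-(3-methylbut-2-en-1-yl)-1,3,2-dioxaborolane | CC(C)=CCB1OC(C)(C)C(C)(C)O1 | starting material
15 | 2,4-bis(methoxymethoxy)-5-(2-methylbut-3-en-2-yl)benzaldehyde | C=CC(C)(C)c1cc(C=O)c(OCOC)cc1OCOC | intermediate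
16 | 1-[3,4-bis(methoxymethoxy)-2,5-bis(3-methylbut-2-en-1-yl)phenyl]-3-hydroxy-3-[2,4-bis(methoxymethoxy)-5-(2-methylbut-3-en-2-yl)phenyl]propan-1-one (racemic, not isolated) | C=CC(C)(C)c1cc(C(O)CC(=O)c2cc(CC=C(C)C)c(OCOC)c(OCOC)c2CC=C(C)C)c(OCOC)cc1OCOC | intermediate
17 | (E)-1-[3,4-bis(methoxymethoxy)-2,5-bis(3-methylbut-2-en-1-yl)phenyl]-3-[2,4-bis(methoxymethoxy)-5-(2-methylbut-3-en-2-yl)phenyl]prop-2-en-1-one | C=CC(C)(C)c1cc(/C=C/C(=O)c2cc(CC=C(C)C)c(OCOC)c(OCOC)c2CC=C(C)C)c(OCOC)cc1OCOC | intermediate
18 | 1-[3,4-bis(methoxymethoxy)-2,5-bis(3-methylbut-2-en-1-yl)phenyl]-3-[2,4-bis(methoxymethoxy)-5-(2-methylbut-3-en-2-yl)phenyl]propan-1-one | C=CC(C)(C)c1cc(CCC(=O)c2cc(CC=C(C)C)c(OCOC)c(OCOC)c2CC=C(C)C)c(OCOC)cc1OCOC | intermediate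
19 | 1-[3,4-dihydroxy-2,5-bis(3-methylbut-2-en-1-yl)phenyl]-3-[2,4-dihydroxy-5-(2-methylbut-3-en-2-yl)phenyl]propan-1-one | C=CC(C)(C)c1cc(CCC(=O)c2cc(CC=C(C)C)c(O)c(O)c2CC=C(C)C)c(O)cc1O | intermediate
20 | rac-1-[3,4-dihydroxy-2,5-bis(3-methylbut-2-en-1-yl)phenyl]-3-[2,4-dihydroxy-5-(2-methylbut-3-en-2-yl)phenyl]propan-1-ol | C=CC(C)(C)c1cc(CCC(O)c2cc(CC=C(C)C)c(O)c(O)c2CC=C(C)C)c(O)cc1O | intermediate
21 | 4-{3-[2,4-dihydroxy-5-(2-methylbut-3-en-2-yl)phenyl]propylidene}-2-hydroxy-3,6-bis(3-methylbut-2-en-1-yl)cyclohexa-2,5-dien-1-one (not isolated) | C=CC(C)(C)c1cc(CCC=C2C=C(CC=C(C)C)C(=O)C(O)=C2CC=C(C)C)c(O)cc1O | intermediate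
22 | (2S)-2-[3,4-dihydroxy-2,5-bis(3-methylbut-2-en-1-yl)phenyl]-6-(2-methylbut-3-en-2-yl)-3,4-dihydro-2H-chromen-7-ol | C=CC(C)(C)c1cc2c(cc1O)O[C@H](c1cc(CC=C(C)C)c(O)c(O)c1CC=C(C)C)CC2 | target

**Step count and risks**

Total steps: 14. Longest linear sequence: 12 steps (1 → 2 → 4 → 6 → 7 → 8 → 10 → 11 → 17 → 18 → 19 → 20 → 22; steps 1–7 and 10–14).

Steps most likely to fail:

1. Step 14. Three processes could erode the enantiomeric purity:
   - re-ionisation of the O1–C2 bond of the product, which is itself a 4-hydroxybenzyl aryl ether;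
   - unselective ring closure by adventitious acid before the catalyst is engaged;
   - weak facial discrimination because the free 3′- and 7-hydroxyls offer competing hydrogen-bond sites.

   The fallback gives up asymmetric induction in favour of resolution. It sets out from 20 and comes back at 22. Compound 20 would be closed with an achiral acid (diphenyl phosphate, CH2Cl2, 0 °C) to rac-2-[3,4-dihydroxy-2,5-bis(3-methylbut-2-en-1-yl)phenyl]-6-(2-methylbut-3-en-2-yl)-3,4-dihydro-2H-chromen-7-ol F1. The enantiomers would then be separated by preparative chromatography on a chiral stationary phase, the (2S)-enantiomer being 22.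

2. Step 9. The allylpalladium intermediate may isomerise (σ–π–σ) before reductive elimination and give the linear prenyl isomer. Reductive elimination at the position ortho to the MOM ether may also be so slow that protodeboronation of 14 wins.

   The fallback reverses the polarity of the coupling and sets the regiochemistry by an SN2′ displacement. It sets out from 13 and comes back at 15.
   - The aldehyde would be masked as the acetal 1-bromo-5-(dimethoxymethyl)-2,4-bis(methoxymethoxy)benzene F2 (HC(OMe)3, MeOH, cat. PPTS).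
   - Magnesium insertion (Mg, LiCl, THF) would give the aryl Grignard reagent. Copper-mediated anti-SN2′ substitution (CuBr·SMe2, THF, 0 °C) of 3-methylbut-2-en-1-yl pyridine-2-carboxylate F3 (from 3-methylbut-2-en-1-ol and picolinic acid, DCC, DMAP) would then place the aryl group on the tertiary carbon, giving 1-(dimethoxymethyl)-2,4-bis(methoxymethoxy)-5-(2-methylbut-3-en-2-yl)benzene F4.
   - Mild hydrolysis (PPTS, acetone–H2O, rt) would return 15.

3. Step 12. The liberated phenols may add under acid catalysis to the neighbouring prenyl and 1,1-dimethylallyl double bonds (chroman and dihydrobenzofuran formation). The 3-(2-hydroxyaryl)propanone may also undergo cyclodehydration to a flavene.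

   The fallback avoids protic acid altogether. It sets out from 18 and comes back at 19. The four aryl MOM ethers would be exchanged for silyl ethers under non-protic conditions (TESOTf, 2,2′-bipyridyl, CH2Cl2, 0 °C). This would give 1-[3,4-bis(triethylsilyloxy)-2,5-bis(3-methylbut-2-en-1-yl)phenyl]-3-[2,4-bis(triethylsilyloxy)-5-(2-methylbut-3-en-2-yl)phenyl]propan-1-one F5. Buffered fluoride (TBAF, AcOH, THF, 0 °C) would then release 19.

Further compounds
F1 | step 14 | rac-2-[3,4-dihydroxy-2,5-bis(3-methylbut-2-en-1-yl)phenyl]-6-(2-methylbut-3-en-2-yl)-3,4-dihydro-2H-chromen-7-ol | C=CC(C)(C)c1cc2c(cc1O)OC(c1cc(CC=C(C)C)c(O)c(O)c1CC=C(C)C)CC2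
F2 | step 9 | 1-bromo-5-(dimethoxymethyl)-2,4-bis(methoxymethoxy)benzene | COC(OC)c1cc(Br)c(OCOC)cc1OCOC
F3 | step 9 | 3-methylbut-2-en-1-yl pyridine-2-carboxylate | CC(C)=CCOC(=O)c1ccccn1
F4 | step 9 | 1-(dimethoxymethyl)-2,4-bis(methoxymethoxy)-5-(2-methylbut-3-en-2-yl)benzene | C=CC(C)(C)c1cc(C(OC)OC)c(OCOC)cc1OCOC
F5 | step 12 | 1-[3,4-bis(triethylsilyloxy)-2,5-bis(3-methylbut-2-en-1-yl)phenyl]-3-[2,4-bis(triethylsilyloxy)-5-(2-methylbut-3-en-2-yl)phenyl]propan-1-one | C=CC(C)(C)c1cc(CCC(=O)c2cc(CC=C(C)C)c(O[Si](CC)(CC)CC)c(O[Si](CC)(CC)CC)c2CC=C(C)C)c(O[Si](CC)(CC)CC)cc1O[Si](CC)(CC)CC
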